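## The problem

The target **13** is a linear tridepside: three orsellinate-type benzene rings joined by two aryl ester bonds, the ring C carbonyl to the ring B 4-oxygen and the ring B carbonyl to the ring A 4-oxygen. No ring is fused and no chain is built, so the work is ester formation and the placing of oxygen substituents. There are no stereocentres; every selectivity question is one of site: which hydroxyl is acylated, which is methylated, which C–H is oxidised. Ring A carries a methyl ether at C2 whereas rings B and C carry free hydroxyls at C2 (ring C also at C4), so the ring A ether must be set while its oxygen is the only free one. The aryl ester links are cleaved or transferred by hydroxide, alkoxides, amines and phenoxides, and the free resorcinol of ring C is sensitive to oxidants, so the late steps must be neutral or acidic. In rings B and C the acyl carbon C1 lies between a hydroxyl (C2) and a methyl (C6); such 2,6-disubstituted benzoic acids esterify poorly with phenols. The same feature is the opening: without the C2 hydroxyls, the ring B and ring C benzoates each have one ortho hydrogen and one ortho methyl, so an ester-directed metalation has exactly one site per ring. The ring A ester, flanked by OMe (C2) and Me (C6), has none.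

## Retrosynthesis

**13 ⇒ 12 ⇒ 11 ⇒ 10.** The first cut removes the two aryl C2–O bonds of rings B and C. Cutting an ester bond first would instead return 2,6-disubstituted acids with the coupling and protecting-group problems they bring. The precursor **10** has two oxygens fewer and both of its acyl units come from one acid. A benzyl ether on the ring C 4-oxygen is not expected to survive hot trifluoroacetic acid with a trivalent iodine oxidant (acidolysis, benzyl cation transfer to the rings, benzylic oxidation). The phenol is therefore carried free into the step and capped in the flask by trifluoroacetic anhydride as trifluoroacetate **11**. The oxygenation gives the tris(trifluoroacetate) **12**, and neutral aqueous work-up releases all three phenols of **13**. The forward reaction must deliver two oxygenations directed by weakly donating aryl ester carbonyls, on the acyl side only, without oxidising the ring A anisole or breaking an ester.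

**10 ⇒ 9.** The O–benzyl bond on ring C is cut. The benzyl ether is needed only while the chain is assembled, and hydrogenolysis removes it under neutral conditions that leave the depside links alone.

**9 ⇒ 8 + 4.** The ester bond between the ring C acyl carbon and the ring B 4-oxygen is cut, giving phenol **8** and 4-(benzyloxy)-2-methylbenzoic acid **4**. Cutting the ring B–ring A ester first would need a ring B–C acid with its own carboxyl protection; the linear order uses **4** twice and needs none. The forward step is an ordinary carbodiimide esterification of a mono-ortho-substituted acid.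

**8 ⇒ 7 ⇒ 6.** The benzyl ether of ring B is restored (**7**), then the O–CH3 bond at the ring A 2-oxygen is cut (**6**). In **6** that hydroxyl is the only free one, so the methylation has no site problem; it must only spare the aryl ester.

**6 ⇒ 4 + 5.** The ring B–ring A ester is cut to acid **4** and methyl orsellinate **5**. The forward acylation must occur at the 4-hydroxyl of **5**; the 2-hydroxyl is hydrogen-bonded to the ester carbonyl and hindered by it. This avoids protecting ring A.

**4 ⇒ 1 + 2.** The acid comes from 4-hydroxy-2-methylbenzoic acid **1** and benzyl bromide **2** by double benzylation to **3** and saponification of the ester.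

## Roads not taken

**Alternative 1:** The cut runs through ring C at C1–C6 and C3–C4, back to tert-butyl acetoacetate **A1** and methyl crotonate **A2**. Forward, KOtBu would bring about Michael addition and Claisen closure to the cyclic dione **A3** (tert-butyl dihydroorsellinate, racemic; its one stereocentre is erased later). Dehydrogenation would give tert-butyl orsellinate **A4**.
- Merits: cheap materials and a robust annulation; both oxygens come from carbonyl groups, so no arene is oxidised.
- Weak points: it makes an orsellinate monomer, and the methyl ester **5** can be bought. After two added steps the route still needs phenol protection, ester cleavage and esterification of a 2,6-disubstituted acid with a phenol, twice if ring B is made the same way. No depside bond is formed.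
- Comparison: each step of this road is more certain than step 7. The chosen plan sets against it a route of seven steps, acids that esterify easily, and both crowded positions created in one operation after the chain exists.

**Alternative 2:** The cut removes C1–C2, C2–C3 and C4–C5 of ring C. It leads back to the diazomethyl enone ester **A5**, already attached to a ring A–B depside with a benzylated ring B 2-oxygen, and (triisopropylsilyloxy)acetylene **A6**. Forward, irradiation would cause Wolff rearrangement to a vinylketene; cycloaddition with **A6**, four-electron ring opening, six-electron electrocyclisation and tautomerisation would give **A7**.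
- Merits: the substitution pattern of ring C follows from connectivity, and the ester to ring B is made from an unhindered enoate before the crowded ring exists. This is the same logic as the chosen plan.
- Weak points: aryl esters are liable to photo-Fries rearrangement under the irradiation. **A5** needs several steps and a diazo transfer on a depside, and **A6** is a sensitive reagent. Only ring C is built, so ring B must still arrive as a hindered 2-benzyloxy acid, and two different protecting groups remain at the end.
- Comparison: regiochemical certainty for ring C is at least as good as in the chosen plan, which relies on a blocking methyl group and a chelate-size preference. The chosen plan sets against it that both rings are handled in one step, in roughly half the operations, without photochemistry or diazo compounds.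

**Alternative 3:** The cut takes the ring B–ring A ester C–O bond and C1–C6 of ring B, back to the ring A phenol **A9** and the diketo-dioxinone **A8**. Forward, heating **A8** would release the acylketene **A10**, which **A9** would trap to give the triketo ester **A11**. Mild base would then fold it by aldol condensation and aromatisation to the didepside **A12**, with both ring B hydroxyls free.
- Merits: ketene capture is indifferent to the crowding that hampers 2,6-disubstituted acids, the oxygens fall into place from the chain, and ring B needs no protecting group. Its key step is more secure than step 7.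
- Weak points: **A8** needs several steps of enolate acylation, and **A9** needs three steps from **5**. The sequence stops at **A12**, so ring C must still be added, either by a second ketene capture and base-mediated aromatisation next to a base-sensitive depside bond, or by a classical hindered esterification with protecting groups.
- Comparison: this road is ahead in reliability. The chosen plan sets against it one inexpensive aromatic acid for both rings B and C, no polycarbonyl intermediates, and two oxygens installed in a single step.

Key step: step 7

Assumption: aryl benzoate (depside) carbonyls are taken to direct ruthenation as the alkyl benzoate carbonyls do on which this hydroxylation is established, though as weaker donors; all compounds are achiral.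

## Route

Step 1
Reactants: 1 4-hydroxy-2-methylbenzoic acid; 2 benzyl bromide
Product: 4 4-(benzyloxy)-2-methylbenzoic acid, via benzyl 4-(benzyloxy)-2-methylbenzoate 3 (not isolated)
Conditions: BnBr (2.3 equiv), K2CO3, DMF, 60 °C; aqueous work-up, crude 3 used directly; then NaOH, THF/H2O, 65 °C; then aq. HCl
Reagents that add atoms: sodium hydroxide, [Na+].[OH-]
Why: Williamson O-alkylation of carboxylate and phenoxide gives 3; saponification then cleaves only the benzyl ester, the benzyl aryl ether being inert to hydroxide, and acidification releases 4.

Step 2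
Reactants: 4 4-(benzyloxy)-2-methylbenzoic acid; 5 methyl 2,4-dihydroxy-6-methylbenzoate (methyl orsellinate)
Product: 6 methyl 4-{[4-(benzyloxy)-2-methylbenzoyl]oxy}-2-hydroxy-6-methylbenzoate
Conditions: DCC, DMAP (cat.), CH2Cl2, 0 °C to rt
Reagents that add atoms: none
Why: Steglich esterification; acid 4 has one ortho substituent and is activated readily, and in 5 only the 4-hydroxyl is free, the 2-hydroxyl being hydrogen-bonded to and hindered by the ester carbonyl, so acylation should occur at O4.

Step 3
Reactants: 6 methyl 4-{[4-(benzyloxy)-2-methylbenzoyl]oxy}-2-hydroxy-6-methylbenzoate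
Product: 7 methyl 4-{[4-(benzyloxy)-2-methylbenzoyl]oxy}-2-methoxy-6-methylbenzoate
Conditions: MeI (excess), K2CO3, acetone, 45 °C
Reagents that add atoms: iodomethane, CI
Why: Williamson methylation of the only free hydroxyl; the electron-rich, mono-ortho-substituted aryl benzoate should tolerate anhydrous carbonate, and the phenoxide is meta to the acyloxy group, so no intramolecular acyl shift is possible.

Step 4
Reactants: 7 methyl 4-{[4-(benzyloxy)-2-methylbenzoyl]oxy}-2-methoxy-6-methylbenzoate
Product: 8 methyl 4-[(4-hydroxy-2-methylbenzoyl)oxy]-2-methoxy-6-methylbenzoate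
Conditions: H2 (1 atm), Pd/C (10 wt% Pd), EtOAc, rt
Reagents that add atoms: none
Why: Hydrogenolysis of the benzyl aryl ether; aryl ester, methyl ester and methyl ether are inert, and the ester solvent excludes transesterification.

Step 5
Reactants: 4 4-(benzyloxy)-2-methylbenzoic acid; 8 methyl 4-[(4-hydroxy-2-methylbenzoyl)oxy]-2-methoxy-6-methylbenzoate
Product: 9 methyl 4-[(4-{[4-(benzyloxy)-2-methylbenzoyl]oxy}-2-methylbenzoyl)oxy]-2-methoxy-6-methylbenzoate
Conditions: DCC, DMAP (cat.), CH2Cl2, 0 °C to rt
Reagents that add atoms: none
Why: Second Steglich esterification with the same mono-ortho-substituted acid; phenol 8 is the only nucleophile present.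

Step 6
Reactants: 9 methyl 4-[(4-{[4-(benzyloxy)-2-methylbenzoyl]oxy}-2-methylbenzoyl)oxy]-2-methoxy-6-methylbenzoate
Product: 10 methyl 4-({4-[(4-hydroxy-2-methylbenzoyl)oxy]-2-methylbenzoyl}oxy)-2-methoxy-6-methylbenzoate
Conditions: H2 (1 atm), Pd/C (10 wt% Pd), THF/EtOAc, rt
Reagents that add atoms: none
Why: Hydrogenolysis as in step 4; it removes, under neutral conditions that spare both depside links, the benzyl group that would not survive the acid and oxidant of step 7.

Step 7
Reactants: 10 methyl 4-({4-[(4-hydroxy-2-methylbenzoyl)oxy]-2-methylbenzoyl}oxy)-2-methoxy-6-methylbenzoate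
Product: 13 methyl 4-({4-[(2,4-dihydroxy-6-methylbenzoyl)oxy]-2-hydroxy-6-methylbenzoyl}oxy)-2-methoxy-6-methylbenzoate (the target), via ring C 4-O-trifluoroacetate 11 (not isolated), via tris(trifluoroacetate) 12 (not isolated)
Conditions: TFAA, TFA, rt; then [RuCl2(p-cymene)]2 (5 mol%), PhI(OCOCF3)2 (2.6 equiv), TFA/TFAA, 80 °C; then THF/H2O, pH 7 buffer (NaH2PO4/Na2HPO4), rt
Reagents that add atoms: [bis(trifluoroacetoxy)iodo]benzene, FC(F)(F)C(=O)OI(OC(=O)C(F)(F)F)c1ccccc1
Why: Ruthenium-catalysed, ester-directed ortho C–H oxygenation of benzoates, the reaction type established for alkyl benzoates with divalent ruthenium and a trivalent iodine oxidant in TFA/TFAA. TFAA first caps the ring C phenol of 10 as trifluoroacetate 11, so that no free phenol meets the oxidant and ring C becomes a 4-acyloxybenzoate like ring B. In the acid the chlorides of [RuCl2(p-cymene)]2 are exchanged for trifluoroacetate, the carbonyl oxygen of each depside ester binds divalent ruthenium, and carboxylate-assisted C–H cleavage gives a five-membered ruthenacycle at the one free ortho carbon of ring B and of ring C. PhI(OCOCF3)2 oxidises each metallacycle to tetravalent ruthenium, C–O reductive elimination releases the aryl trifluoroacetate and divalent ruthenium, and two such cycles give 12. The buffered work-up hydrolyses the three aryl trifluoroacetates, far more labile than the benzoate links, to 13. No ring closes and no stereocentre is formed. The site selectivity needed is secured by the methyl on the other ortho carbon of rings B and C, by the absence of any ortho hydrogen beside the ring A ester, and by the preference for the five-membered acyl-side chelate over the six-membered one reaching the hydrogens ortho to the ester oxygens. Over-oxidation is held back by the electron-withdrawing acyloxy and trifluoroacetoxy groups on every ring and by each new oxygen staying masked as a trifluoroacetate until work-up.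

## Compound list

1 | 4-hydroxy-2-methylbenzoic acid | Cc1cc(O)ccc1C(=O)O | starting material
2 | benzyl bromide | BrCc1ccccc1 | starting material
3 | benzyl 4-(benzyloxy)-2-methylbenzoate | Cc1cc(OCc2ccccc2)ccc1C(=O)OCc1ccccc1 | intermediate
4 | 4-(benzyloxy)-2-methylbenzoic acid | Cc1cc(OCc2ccccc2)ccc1C(=O)O | intermediate
5 | methyl 2,4-dihydroxy-6-methylbenzoate (methyl orsellinate) | COC(=O)c1c(C)cc(O)cc1O | starting material
6 | methyl 4-{[4-(benzyloxy)-2-methylbenzoyl]oxy}-2-hydroxy-6-methylbenzoate | COC(=O)c1c(C)cc(OC(=O)c2c(C)cc(OCc3ccccc3)cc2)cc1O | intermediate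
7 | methyl 4-{[4-(benzyloxy)-2-methylbenzoyl]oxy}-2-methoxy-6-methylbenzoate | COC(=O)c1c(C)cc(OC(=O)c2c(C)cc(OCc3ccccc3)cc2)cc1OC | intermediate
8 | methyl 4-[(4-hydroxy-2-methylbenzoyl)oxy]-2-methoxy-6-methylbenzoate | COC(=O)c1c(C)cc(OC(=O)c2c(C)cc(O)cc2)cc1OC | intermediate
9 | methyl 4-[(4-{[4-(benzyloxy)-2-methylbenzoyl]oxy}-2-methylbenzoyl)oxy]-2-methoxy-6-methylbenzoate | COC(=O)c1c(C)cc(OC(=O)c2c(C)cc(OC(=O)c3c(C)cc(OCc4ccccc4)cc3)cc2)cc1OC | intermediate
10 | methyl 4-({4-[(4-hydroxy-2-methylbenzoyl)oxy]-2-methylbenzoyl}oxy)-2-methoxy-6-methylbenzoate | COC(=O)c1c(C)cc(OC(=O)c2c(C)cc(OC(=O)c3c(C)cc(O)cc3)cc2)cc1OC | intermediate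
11 | ring C 4-O-trifluoroacetate of 10 | COC(=O)c1c(C)cc(OC(=O)c2c(C)cc(OC(=O)c3c(C)cc(OC(=O)C(F)(F)F)cc3)cc2)cc1OC | intermediate
12 | tris(trifluoroacetate) of 13 (trifluoroacetyl on the ring B 2-oxygen and the ring C 2- and 4-oxygens) | COC(=O)c1c(C)cc(OC(=O)c2c(C)cc(OC(=O)c3c(C)cc(OC(=O)C(F)(F)F)cc3OC(=O)C(F)(F)F)cc2OC(=O)C(F)(F)F)cc1OC | intermediate
13 | methyl 4-({4-[(2,4-dihydroxy-6-methylbenzoyl)oxy]-2-hydroxy-6-methylbenzoyl}oxy)-2-methoxy-6-methylbenzoate (CNP0503951.0) | COC(=O)c1c(C)cc(OC(=O)c2c(C)cc(OC(=O)c3c(C)cc(O)cc3O)cc2O)cc1OC | target

## Step count and least certain steps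

Total: 7 steps. Longest linear sequence: 7 steps (steps 1 to 7; acid 4 from step 1 is used in step 2 and again in step 5).

**Step 7 (key step).** Three processes may spoil it:
- Cyclometalation may be slow at the weakly donating aryl ester carbonyls, so that the oxidant is consumed while mono-oxygenated material remains.
- The ring A anisole may be oxidised, by electron transfer to the iodine reagent or by oxygenation para to the methoxy group.
- A depside link may undergo acid-promoted acyl–oxygen scission at 80 °C.

The fallback gives up late oxygenation and carries the oxygens in from the start; it sets out from 5 and 2 and comes back at 13. Dibenzylation of 5 (BnBr, K2CO3, DMF, 70 °C) would give methyl 2,4-bis(benzyloxy)-6-methylbenzoate F1, and saponification (KOH, DMSO/H2O, 90 °C) 2,4-bis(benzyloxy)-6-methylbenzoic acid F2. Esterification of F2 with the 4-hydroxyl of 5 through the mixed trifluoroacetic anhydride (TFAA, toluene, rt) would give methyl 4-{[2,4-bis(benzyloxy)-6-methylbenzoyl]oxy}-2-hydroxy-6-methylbenzoate F3. Methylation (MeI, K2CO3, acetone) would give methyl 4-{[2,4-bis(benzyloxy)-6-methylbenzoyl]oxy}-2-methoxy-6-methylbenzoate F4. Hydrogenolysis (H2, Pd/C, EtOAc) would give methyl 4-[(2,4-dihydroxy-6-methylbenzoyl)oxy]-2-methoxy-6-methylbenzoate F5. A second TFAA-mediated esterification with F2, at the unchelated ring B 4-hydroxyl, would give methyl 4-[(4-{[2,4-bis(benzyloxy)-6-methylbenzoyl]oxy}-2-hydroxy-6-methylbenzoyl)oxy]-2-methoxy-6-methylbenzoate F6, and hydrogenolysis would give 13.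

**Step 3.** O-Methylation of the hydrogen-bonded phenol may be slow enough for carbonate-mediated cleavage or intermolecular transfer of the aryl ester to compete. The fallback sets the methyl ether before any depside bond exists; it sets out from 5 and 2 and comes back at 7. Benzylation of 5 at the 4-hydroxyl (BnBr, 1.05 equiv, K2CO3, acetone, reflux) would give methyl 4-(benzyloxy)-2-hydroxy-6-methylbenzoate F7. Methylation (MeI, K2CO3, DMF, 50 °C) would give methyl 4-(benzyloxy)-2-methoxy-6-methylbenzoate F8. Hydrogenolysis (H2, Pd/C, EtOAc) would give methyl 4-hydroxy-2-methoxy-6-methylbenzoate F9, which is esterified with 4 (DCC, DMAP) to give 7.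

**Step 5.** Phenol 8 is a weak nucleophile and is itself an aryl ester. Rearrangement of the activated acid to the N-acylurea, or acyl exchange between depside molecules under nucleophilic catalysis, may outrun the desired acylation. The fallback joins rings C and B first, so that no coupling partner carries both a free phenol and a depside bond; it sets out from 1 and 4 and comes back at 9. Carboxylate alkylation of 1 (allyl bromide, KHCO3, DMF, rt) would give prop-2-en-1-yl 4-hydroxy-2-methylbenzoate F10. Esterification with 4 (DCC, DMAP) would give prop-2-en-1-yl 4-{[4-(benzyloxy)-2-methylbenzoyl]oxy}-2-methylbenzoate F11. Deallylation (Pd(PPh3)4, N-methylaniline, THF, rt) would give 4-{[4-(benzyloxy)-2-methylbenzoyl]oxy}-2-methylbenzoic acid F12. Acylation of 5 at its 4-hydroxyl as in step 2 would give methyl 4-[(4-{[4-(benzyloxy)-2-methylbenzoyl]oxy}-2-methylbenzoyl)oxy]-2-hydroxy-6-methylbenzoate F13, and methylation as in step 3 would give 9.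

## Further compounds

F1 | step 7 | methyl 2,4-bis(benzyloxy)-6-methylbenzoate | COC(=O)c1c(C)cc(OCc2ccccc2)cc1OCc1ccccc1
F2 | step 7 | 2,4-bis(benzyloxy)-6-methylbenzoic acid | OC(=O)c1c(C)cc(OCc2ccccc2)cc1OCc1ccccc1
F3 | step 7 | methyl 4-{[2,4-bis(benzyloxy)-6-methylbenzoyl]oxy}-2-hydroxy-6-methylbenzoate | COC(=O)c1c(C)cc(OC(=O)c2c(C)cc(OCc3ccccc3)cc2OCc2ccccc2)cc1O
F4 | step 7 | methyl 4-{[2,4-bis(benzyloxy)-6-methylbenzoyl]oxy}-2-methoxy-6-methylbenzoate | COC(=O)c1c(C)cc(OC(=O)c2c(C)cc(OCc3ccccc3)cc2OCc2ccccc2)cc1OC
F5 | step 7 | methyl 4-[(2,4-dihydroxy-6-methylbenzoyl)oxy]-2-methoxy-6-methylbenzoate | COC(=O)c1c(C)cc(OC(=O)c2c(C)cc(O)cc2O)cc1OC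
F6 | step 7 | methyl 4-[(4-{[2,4-bis(benzyloxy)-6-methylbenzoyl]oxy}-2-hydroxy-6-methylbenzoyl)oxy]-2-methoxy-6-methylbenzoate | COC(=O)c1c(C)cc(OC(=O)c2c(C)cc(OC(=O)c3c(C)cc(OCc4ccccc4)cc3OCc3ccccc3)cc2O)cc1OC
F7 | step 3 | methyl 4-(benzyloxy)-2-hydroxy-6-methylbenzoate | COC(=O)c1c(C)cc(OCc2ccccc2)cc1O
F8 | step 3 | methyl 4-(benzyloxy)-2-methoxy-6-methylbenzoate | COC(=O)c1c(C)cc(OCc2ccccc2)cc1OC
F9 | step 3 | methyl 4-hydroxy-2-methoxy-6-methylbenzoate | COC(=O)c1c(C)cc(O)cc1OC
F10 | step 5 | prop-2-en-1-yl 4-hydroxy-2-methylbenzoate | C=CCOC(=O)c1c(C)cc(O)cc1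
F11 | step 5 | prop-2-en-1-yl 4-{[4-(benzyloxy)-2-methylbenzoyl]oxy}-2-methylbenzoate | C=CCOC(=O)c1c(C)cc(OC(=O)c2c(C)cc(OCc3ccccc3)cc2)cc1
F12 | step 5 | 4-{[4-(benzyloxy)-2-methylbenzoyl]oxy}-2-methylbenzoic acid | OC(=O)c1c(C)cc(OC(=O)c2c(C)cc(OCc3ccccc3)cc2)cc1
F13 | step 5 | methyl 4-[(4-{[4-(benzyloxy)-2-methylbenzoyl]oxy}-2-methylbenzoyl)oxy]-2-hydroxy-6-methylbenzoate | COC(=O)c1c(C)cc(OC(=O)c2c(C)cc(OC(=O)c3c(C)cc(OCc4ccccc4)cc3)cc2)cc1O
A1 | alternative 1 | tert-butyl acetoacetate | CC(=O)CC(=O)OC(C)(C)C
A2 | alternative 1 | methyl (E)-but-2-enoate (methyl crotonate) | C/C=C/C(=O)OC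
A3 | alternative 1 | tert-butyl 2,4-dihydroxy-6-methylcyclohexa-1,3-diene-1-carboxylate (dienol form of tert-butyl dihydroorsellinate; racemic, 6S enantiomer drawn) | C[C@H]1CC(O)=CC(O)=C1C(=O)OC(C)(C)C
A4 | alternative 1 | tert-butyl 2,4-dihydroxy-6-methylbenzoate (tert-butyl orsellinate) | Cc1cc(O)cc(O)c1C(=O)OC(C)(C)C
A5 | alternative 2 | ring A–B depside (ring B 2-O-benzyl) esterified at the ring B 4-oxygen with (E)-5-diazo-3-methyl-4-oxopent-2-enoic acid | COC(=O)c1c(C)cc(OC(=O)c2c(C)cc(OC(=O)/C=C(\C)C(=O)C=[N+]=[N-])cc2OCc2ccccc2)cc1OC
A6 | alternative 2 | (triisopropylsilyloxy)acetylene | C#CO[Si](C(C)C)(C(C)C)C(C)C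
A7 | alternative 2 | tridepside with ring C 4-O-triisopropylsilyl and ring B 2-O-benzyl | COC(=O)c1c(C)cc(OC(=O)c2c(C)cc(OC(=O)c3c(C)cc(O[Si](C(C)C)(C(C)C)C(C)C)cc3O)cc2OCc2ccccc2)cc1OC
A8 | alternative 3 | 6-(2,4-dioxopentyl)-2,2-dimethyl-4H-1,3-dioxin-4-one | CC(=O)CC(=O)CC1=CC(=O)OC(C)(C)O1
A9 | alternative 3 | methyl 4-hydroxy-2-methoxy-6-methylbenzoate (ring A phenol) | COC(=O)c1c(C)cc(O)cc1OC
A10 | alternative 3 | 3,5,7-trioxoocta-1-en-1-one (acylketene) | CC(=O)CC(=O)CC(=O)C=C=O
A11 | alternative 3 | methyl 2-methoxy-6-methyl-4-[(3,5,7-trioxooctanoyl)oxy]benzoate | COC(=O)c1c(C)cc(OC(=O)CC(=O)CC(=O)CC(C)=O)cc1OC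
A12 | alternative 3 | methyl 4-[(2,4-dihydroxy-6-methylbenzoyl)oxy]-2-methoxy-6-methylbenzoate (ring A–B depside with free ring B hydroxyls) | COC(=O)c1c(C)cc(OC(=O)c2c(C)cc(O)cc2O)cc1OC
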